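## The problem

Agecorynin E (12) is a (2S)-flavanone. A tetra-oxygenated benzene ring (ring A: methoxy groups at C5, C6 and C7, ring oxygen O1 on C8a) is fused to a dihydropyranone (ring C), which carries a 4-hydroxy-3-methoxyphenyl group (ring B) at C2. C2 is the only stereocentre, so nothing in the molecule can relay configuration to it; it has to be set by an external chiral catalyst and then kept. It is fragile: C2 is the β-carbon of an aryl ketone and bears an aryloxy leaving group, so base opens ring C by retro-oxa-Michael reaction, and the para-hydroxyl of ring B adds a quinone methide pathway. The C4 ketone should therefore appear late, and the closing steps must avoid base. Ring A is very electron-rich (C8 is activated by three oxygens) and C4a is crowded between the C5 methoxy group and O1, so strong electrophiles and oxidants have to be dosed carefully. The mask on the ring B phenol decides two things: how easily the benzylic C2–O1 bond ionises during assembly, and how gently the end game can be run. The enabling feature is that C4 is an aryl ketone carbon bonded to C4a, which lies ortho to O1. A tether O1–C2–C3 ending in an alkene can therefore be closed onto an iodide at C4a, with the carbonyl carried as an exocyclic methylene. The symmetry of 3,4,5-trimethoxyphenol (6) makes both positions ortho to its hydroxyl equivalent, so the iodide can be placed without a regiochemical question.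

## Retrosynthesis

**12 from 11.** The last cut is the O–C(=O) bond of a tert-butyl carbonate on the ring B oxygen. An acyl-type group is wanted because it keeps ring B from acting as a strong para donor when the C2–O1 bond is made. The tert-butyl carbonate is preferred to a pivalate or acetate because acid removes it without base or nucleophile, which the flavanone needs. A benzyl ether would be electron-donating and would need hydrogenolysis next to the benzylic C2–O1 bond. The forward step only has to liberate the phenol without touching C2.

**11 from 9.** The C4 carbonyl is traced back to the exocyclic C4=CH2 double bond of 9. Carrying the ketone as an alkene removes the acidity at C3, and with it the ring-opening pathway, from every earlier step. It also turns the ketone carbon into something an aryl–alkene coupling can deliver. The forward reaction must cleave a 1,1-disubstituted styrene-type alkene in the presence of two electron-rich arenes.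

**9 from 8.** Ring C is opened at C4–C4a. Closing ring C at O1–C2 by conjugate addition would make the stereocentre in a reversible step. Closing C4–C4a by acid-mediated acylation would expose the β-aryloxy acyl unit to elimination. The aryl–alkene coupling runs under near-neutral conditions and leaves C2 untouched. The precursor 8 is an acyclic aryl homoallyl ether with one stereocentre and an ortho-iodide. The forward reaction must close in the 6-exo sense and leave the new double bond exocyclic.

**8 from 5 and 7.** The ether bond C2–O1 is cut, which splits the molecule into a ring B alcohol and a ring A phenol of similar size. This is the convergent cut; cutting O1–C8a would need a doubly functionalised ring A partner. The forward reaction is a Mitsunobu etherification. It must proceed by clean SN2 inversion at a benzylic carbon, so alcohol 5 has to be R and ring B must not be a strong donor.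

**5 from 2 and 3; 2 from 1.** The C2–C3 bond is cut to aldehyde 2 and allylboronic acid pinacol ester (3). The stereocentre then comes from a catalytic enantioselective allylboration of an aromatic aldehyde, a reaction class that tolerates substituted benzaldehydes well. Aldehyde 2 is the tert-butyl carbonate of vanillin (1). The forward reaction must give the R carbinol with high selectivity.

**7 from 6.** The C–I bond is cut back to phenol 6. Its only free ring positions are the two equivalent carbons ortho to the hydroxyl, so mono-iodination gives a single isomer. The forward reaction must stop at one iodine and not oxidise the phenol.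

## Roads not taken

**Alternative 1:** Ring C is cut at C2–C3 and C4–C4a together. A chiral Brønsted acid of the binaphthyl phosphoric acid family would ionise the diaryl acetal A2, which carries two aryloxy groups derived from 6 on the ring B benzylic carbon. Ethyl vinyl ether A3 would add through its CH2 terminus to the resulting oxocarbenium carbon, and the new cation at C4 would be trapped by the ortho carbon of ring A to give the 2,4-cis chroman A1.
- Merits: two carbon–carbon bonds, ring C and the C2 stereocentre arise in one operation from very simple pieces. The symmetry of ring A removes any regiochemical issue in the ring closure.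
- Weak points: the absolute configuration would depend on ion pairing between a chiral anion and an oxocarbenium ion that has no hydrogen-bonding handle, an event far less developed than its nitrogen counterpart. The electron-rich, benzyl-protected ring B makes the C2–O1 bond of A1 ionisable under the same acid, so selectivity could erode after the fact. One aryloxy unit is lost as a leaving group. The C4 ethyl ether still has to be converted to the ketone and the benzyl group removed.
- Comparison: this road is shorter on paper (about five steps) and builds more in its key step. The chosen plan sets against it a stereocentre made by a dependable catalytic allylboration and passed on by a stereospecific substitution, at the cost of about two more steps and stoichiometric Mitsunobu by-products.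

**Alternative 2:** The cut is the C3=C4 double bond of the flavene A4. Ring-closing metathesis of the diene A5 with the second-generation Grubbs catalyst (H2IMes)(PCy3)Cl2Ru=CHPh would join the allyl ether vinyl group to an ortho-vinyl group on ring A.
- Merits: the C2–O1 bond of A5 could be formed enantioselectively by allylic etherification with [Ir(cod)Cl]2 and a chiral phosphoramidite ligand. That is catalytic, avoids substitution at an ionisable benzylic alcohol, and is better than the Mitsunobu step in both atom economy and risk. The metathesis itself is reliable for this diene type.
- Weak points: the phenol partner needs an ortho-vinyl group (one more cross-coupling from 7). After ring closure the C4 oxygen has to be introduced regioselectively by Markovnikov hydration and oxidation, since hydroboration would deliver oxygen to C3. A4 is a 2-aryl-2H-chromene and can open reversibly to an ortho-quinone methide by 6π electrocyclic ring opening under light or heat, which threatens C2.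
- Comparison: step count is similar or slightly longer. The chosen plan answers the better C–O bond formation of this road with a saturated C3 throughout, so C2 always sits in a configurationally stable ether, and with a C4 oxidation that involves no regiochemical choice.

**Alternative 3:** The cut is O1–C8a. Pd(OAc)2, a bulky di-tert-butyl biarylphosphine and Cs2CO3 would couple the C2 hydroxyl of the bromo alcohol A7 with the aryl bromide carbon to close ring C and give the silyl-protected chromanol A6.
- Merits: the benzylic C2–O bond is never broken, so the configuration set at the carbinol stage is carried with retention. This is intrinsically safer for C2 than an inversion at a benzylic centre. The C4 oxygen is already in place.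
- Weak points: A7 has two stereocentres and two benzylic hydroxyls that must be differentiated, and the C4 centre is made only to be oxidised away later. Palladium alkoxides of secondary benzylic alcohols can undergo β-hydride elimination in competition with C–O bond formation. Silyl removal, oxidation and debenzylation still follow the key step, giving roughly nine to ten steps.
- Comparison: this road is safer at C2. The chosen plan sets against it brevity (seven steps) and a C4 carried at the ketone oxidation level as an alkene, and keeps a retentive copper-catalysed etherification in reserve.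

Key step: step 5

Assumption: the (R)-configured binaphthyl phosphoric acid delivers the allyl group to the re face of aldehyde 2, as it does with benzaldehydes of this type, so that 5 is R. The configuration would be confirmed by Mosher ester analysis, and the S acid used if the sense proved opposite.

## Route

Step 1
Reactants: 1 vanillin
Product: 2 tert-butyl (4-formyl-2-methoxyphenyl) carbonate
Conditions: Boc2O (1.1 equiv), 4-(dimethylamino)pyridine (5 mol %), CH2Cl2, 0 °C → rt
Reagents that add atoms: di-tert-butyl dicarbonate, CC(C)(C)OC(=O)OC(=O)OC(C)(C)C
Why: Nucleophilic-catalysed O-acylation of the phenol; the aldehyde is untouched and the carbonate turns the ring B oxygen from a strong para donor into an acyloxy-type substituent.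

Step 2
Reactants: 2 tert-butyl (4-formyl-2-methoxyphenyl) carbonate; 3 allylboronic acid pinacol ester
Product: 5 tert-butyl [4-[(1R)-1-hydroxybut-3-en-1-yl]-2-methoxyphenyl] carbonate, via pinacol borate ester 4 (not isolated)
Conditions: (R)-3,3'-bis(2,4,6-triisopropylphenyl)-1,1'-binaphthyl-2,2'-diyl hydrogen phosphate (5 mol %), toluene, −30 °C; then H2O (pH 7 buffer), rt
Reagents that add atoms: none
Why: Chiral phosphoric acid-catalysed allylboration through a closed chair transition state in which the acid hydrogen-bonds to a boronate oxygen and its aryl walls shield one aldehyde face; re-face delivery should give the R carbinol, and the borate 4 is hydrolysed on work-up.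

Step 3
Reactants: 6 3,4,5-trimethoxyphenol
Product: 7 2-iodo-3,4,5-trimethoxyphenol
Conditions: N-iodosuccinimide (1.0 equiv), MeCN, 0 °C, dark
Reagents that add atoms: N-iodosuccinimide, O=C1CCC(=O)N1I
Why: Electrophilic aromatic iodination; the two free ring positions are equivalent and both ortho to the hydroxyl, so one equivalent of reagent at low temperature should give a single mono-iodide.

Step 4
Reactants: 5 tert-butyl [4-[(1R)-1-hydroxybut-3-en-1-yl]-2-methoxyphenyl] carbonate; 7 2-iodo-3,4,5-trimethoxyphenol
Product: 8 tert-butyl [4-[(1S)-1-(2-iodo-3,4,5-trimethoxyphenoxy)but-3-en-1-yl]-2-methoxyphenyl] carbonate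
Conditions: PPh3 (1.5 equiv), diisopropyl azodicarboxylate (1.5 equiv), toluene, 0 °C → rt
Reagents that add atoms: none
Why: Mitsunobu etherification; the phenoxide of 7 displaces the alkoxyphosphonium group by SN2 with inversion, turning the R alcohol into the S ether. The para carbonate and meta methoxy group give the benzylic cation no extra stabilisation, which disfavours ionisation, and the hindered tert-butyl carbonate resists acyl transfer.

Step 5
Reactants: 8 tert-butyl [4-[(1S)-1-(2-iodo-3,4,5-trimethoxyphenoxy)but-3-en-1-yl]-2-methoxyphenyl] carbonate
Product: 9 tert-butyl [2-methoxy-4-[(2S)-5,6,7-trimethoxy-4-methylenechroman-2-yl]phenyl] carbonate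
Conditions: Pd(OAc)2 (10 mol %), PPh3 (30 mol %), Ag2CO3 (2 equiv), MeCN (degassed), 80 °C
Reagents that add atoms: none
Why: Pd(OAc)2 is reduced by PPh3 to zerovalent palladium, which inserts into the C4a–I bond; Ag2CO3 removes iodide and gives a cationic arylpalladium that binds the terminal alkene. syn-Carbopalladation places the aryl group on the internal alkene carbon (C4) and palladium on the terminal carbon, forming C4–C4a; the closest known reaction type is the intramolecular Mizoroki–Heck cyclisation of 2-iodoaryl homoallyl ethers to 4-methylenechromans. Ring C closes in the 6-exo-trig mode, which the tether O1–C2–C3 favours over the 7-endo mode. The alkylpalladium has a single β-hydrogen, the one on C4, so β-hydride elimination can only give the exocyclic methylene. No stereocentre is formed, and C2 lies outside all bonds that change, so it is carried through as S. The step needs the double bond to stay exocyclic; the silver salt traps HI and keeps the pathway cationic, so the hydridopalladium species is quenched before it can re-add and move the alkene into ring C. The iodide is used because C4a is flanked by two oxygen-bearing carbons and oxidative addition is slowed by electron density and crowding. The carbonate and the methyl ethers are inert under these anhydrous conditions.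

Step 6
Reactants: 9 tert-butyl [2-methoxy-4-[(2S)-5,6,7-trimethoxy-4-methylenechroman-2-yl]phenyl] carbonate
Product: 11 tert-butyl [2-methoxy-4-[(2S)-5,6,7-trimethoxy-4-oxochroman-2-yl]phenyl] carbonate, via spiro ozonide 10 (not isolated)
Conditions: O3, CH2Cl2, −78 °C (Sudan Red 7B as end-point indicator); then Me2S, −78 °C → rt
Reagents that add atoms: ozone, [O-][O+]=O
Why: Ozonolysis (1,3-dipolar cycloaddition, Criegee rearrangement to the 1,2,4-trioxolane 10, reduction by Me2S); the 1,1-disubstituted styrene-type alkene reacts far faster than the aryl ethers, the indicator dye guards against excess ozone, and the base-free work-up leaves C2 intact.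

Step 7
Reactants: 11 tert-butyl [2-methoxy-4-[(2S)-5,6,7-trimethoxy-4-oxochroman-2-yl]phenyl] carbonate
Product: 12 Agecorynin E, (2S)-2-(4-hydroxy-3-methoxyphenyl)-5,6,7-trimethoxychroman-4-one
Conditions: CF3CO2H/CH2Cl2 (1:4), 0 °C
Reagents that add atoms: none
Why: Acidolysis of the aryl tert-butyl carbonate (loss of the tert-butyl cation as 2-methylpropene, then decarboxylation); no base or nucleophile is present, so the retro-oxa-Michael opening that would scramble C2 is avoided.

## Compound list

1 | vanillin (4-hydroxy-3-methoxybenzaldehyde) | COc1cc(C=O)ccc1O | starting material
2 | tert-butyl (4-formyl-2-methoxyphenyl) carbonate | COc1cc(C=O)ccc1OC(=O)OC(C)(C)C | intermediate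
3 | allylboronic acid pinacol ester | C=CCB1OC(C)(C)C(C)(C)O1 | starting material
4 | tert-butyl [2-methoxy-4-[(1R)-1-[(4,4,5,5-tetramethyl-1,3,2-dioxaborolan-2-yl)oxy]but-3-en-1-yl]phenyl] carbonate (not isolated) | C=CC[C@@H](OB1OC(C)(C)C(C)(C)O1)c1ccc(OC(=O)OC(C)(C)C)c(OC)c1 | intermediate
5 | tert-butyl [4-[(1R)-1-hydroxybut-3-en-1-yl]-2-methoxyphenyl] carbonate | C=CC[C@@H](O)c1ccc(OC(=O)OC(C)(C)C)c(OC)c1 | intermediate
6 | 3,4,5-trimethoxyphenol | COc1cc(O)cc(OC)c1OC | starting material
7 | 2-iodo-3,4,5-trimethoxyphenol | COc1cc(O)c(I)c(OC)c1OC | intermediate
8 | tert-butyl [4-[(1S)-1-(2-iodo-3,4,5-trimethoxyphenoxy)but-3-en-1-yl]-2-methoxyphenyl] carbonate | C=CC[C@H](Oc1cc(OC)c(OC)c(OC)c1I)c1ccc(OC(=O)OC(C)(C)C)c(OC)c1 | intermediate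
9 | tert-butyl [2-methoxy-4-[(2S)-5,6,7-trimethoxy-4-methylenechroman-2-yl]phenyl] carbonate | C=C1C[C@@H](c2ccc(OC(=O)OC(C)(C)C)c(OC)c2)Oc2cc(OC)c(OC)c(OC)c12 | intermediate
10 | tert-butyl [2-methoxy-4-[(2S)-5,6,7-trimethoxyspiro[chroman-4,3'-[1,2,4]trioxolan]-2-yl]phenyl] carbonate (both epimers at the spiro carbon, not isolated) | COc1cc([C@@H]2CC4(OCOO4)c3c(cc(OC)c(OC)c3OC)O2)ccc1OC(=O)OC(C)(C)C | intermediate
11 | tert-butyl [2-methoxy-4-[(2S)-5,6,7-trimethoxy-4-oxochroman-2-yl]phenyl] carbonate | COc1cc([C@@H]2CC(=O)c3c(cc(OC)c(OC)c3OC)O2)ccc1OC(=O)OC(C)(C)C | intermediate
12 | Agecorynin E, (2S)-2-(4-hydroxy-3-methoxyphenyl)-5,6,7-trimethoxychroman-4-one | COc1cc([C@@H]2CC(=O)c3c(cc(OC)c(OC)c3OC)O2)ccc1O | target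

## Step count and risks

Total: 7 steps. Longest linear sequence: 6 steps (steps 1, 2, 4, 5, 6, 7, from vanillin 1); step 3 is a one-step side branch.

**Step 5 (key step).** Oxidative addition at the crowded, electron-rich C4a–I bond may be slow, which would let reductive loss of iodine compete. The exocyclic double bond, which is strained against the C5 methoxy group, may also migrate into ring C by re-addition of the hydridopalladium species; the later cleavage would then break ring C instead of unmasking the ketone. The fallback keeps the C4–C4a bond but changes the mechanism. It sets out from 8 and proceeds as follows: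
- Ozonolysis of the terminal alkene (O3, CH2Cl2, −78 °C; then Me2S) passes through the terminal 1,2,4-trioxolane F1 to the β-aryloxy aldehyde F2.
- An intramolecular Nozaki–Hiyama–Kishi reaction (CrCl2 in excess, catalytic NiCl2, DMF, rt) adds the aryl iodide carbon to the aldehyde and gives the chroman-4-ol F3 as both C4 epimers.
- Dess–Martin periodinane in CH2Cl2 oxidises F3 to the ketone.

The fallback comes back to the route at 11.

**Step 4.** Partial ionisation of the activated benzylic alkoxyphosphonium intermediate would erode the inversion. Elimination towards the conjugated aryl diene could also compete, since the ortho-iodophenol is a hindered nucleophile. The fallback forms the ether from the other side, at O1–C8a, so the benzylic C–O bond is never broken. It sets out from 2 and proceeds as follows: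
- Allylboration with the S enantiomer of the step 2 acid gives, through the S-configured pinacol borate ester F4, the S-configured homoallylic alcohol F5.
- Copper-catalysed O-arylation with 5-iodo-1,2,3-trimethoxybenzene (CuI, 3,4,7,8-tetramethyl-1,10-phenanthroline, Cs2CO3, toluene, 80 °C) gives, with retention, the des-iodo aryl ether F6. The carbonate is the group to watch under the carbonate base.
- N-Iodosuccinimide in MeCN iodinates one of the two equivalent positions ortho to the ether oxygen of ring A.

The fallback comes back to the route at 8.

**Step 6.** Over-oxidation of the tetra-oxygenated ring A by ozone, or an abnormal fragmentation of the carbonyl oxide next to this electron-rich ring, could lower the return of ketone. The fallback avoids ozone. It sets out from 9: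
- Dihydroxylation with catalytic OsO4 and N-methylmorpholine N-oxide in acetone/H2O gives the 4-(hydroxymethyl)chroman-4-ol diol F7.
- NaIO4 in THF/H2O cleaves the diol.

The fallback comes back to the route at 11.

**Step 7.** The tert-butyl cation may alkylate electron-rich positions (C8 of ring A, or ring B next to the freed phenol). Acid-promoted reversible opening of ring C could also erode the configuration at C2. The fallback inverts the order of the last two operations, so the carbonate is removed while no C4 carbonyl is present and mild base is harmless. It sets out from 9:
- K2CO3 in MeOH at rt gives the free-phenol methylenechroman F8.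
- Ozonolysis with one equivalent of O3 in CH2Cl2 at −78 °C, then Me2S, proceeds through the free-phenol spiro ozonide F9. A free guaiacol unit is known to tolerate ozonolysis of a styrene-type alkene.

The fallback comes back to the route at 12.

## Further compounds

F1 | step 5 | tert-butyl [4-[(1S)-1-(2-iodo-3,4,5-trimethoxyphenoxy)-2-(1,2,4-trioxolan-3-yl)ethyl]-2-methoxyphenyl] carbonate (both epimers at the trioxolane carbon, not isolated) | C1OOC(O1)C[C@H](Oc1cc(OC)c(OC)c(OC)c1I)c1ccc(OC(=O)OC(C)(C)C)c(OC)c1
F2 | step 5 | tert-butyl [4-[(1S)-1-(2-iodo-3,4,5-trimethoxyphenoxy)-3-oxopropyl]-2-methoxyphenyl] carbonate | O=CC[C@H](Oc1cc(OC)c(OC)c(OC)c1I)c1ccc(OC(=O)OC(C)(C)C)c(OC)c1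
F3 | step 5 | tert-butyl [4-[(2S)-4-hydroxy-5,6,7-trimethoxychroman-2-yl]-2-methoxyphenyl] carbonate (both C4 epimers) | COc1cc([C@@H]2CC(O)c3c(cc(OC)c(OC)c3OC)O2)ccc1OC(=O)OC(C)(C)C
F4 | step 4 | tert-butyl [2-methoxy-4-[(1S)-1-[(4,4,5,5-tetramethyl-1,3,2-dioxaborolan-2-yl)oxy]but-3-en-1-yl]phenyl] carbonate (not isolated) | C=CC[C@H](OB1OC(C)(C)C(C)(C)O1)c1ccc(OC(=O)OC(C)(C)C)c(OC)c1
F5 | step 4 | tert-butyl [4-[(1S)-1-hydroxybut-3-en-1-yl]-2-methoxyphenyl] carbonate | C=CC[C@H](O)c1ccc(OC(=O)OC(C)(C)C)c(OC)c1
F6 | step 4 | tert-butyl [2-methoxy-4-[(1S)-1-(3,4,5-trimethoxyphenoxy)but-3-en-1-yl]phenyl] carbonate | C=CC[C@H](Oc1cc(OC)c(OC)c(OC)c1)c1ccc(OC(=O)OC(C)(C)C)c(OC)c1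
F7 | step 6 | tert-butyl [4-[(2S)-4-hydroxy-4-(hydroxymethyl)-5,6,7-trimethoxychroman-2-yl]-2-methoxyphenyl] carbonate (both C4 epimers) | COc1cc([C@@H]2CC(O)(CO)c3c(cc(OC)c(OC)c3OC)O2)ccc1OC(=O)OC(C)(C)C
F8 | step 7 | 2-methoxy-4-[(2S)-5,6,7-trimethoxy-4-methylenechroman-2-yl]phenol | C=C1C[C@@H](c2ccc(O)c(OC)c2)Oc2cc(OC)c(OC)c(OC)c12
F9 | step 7 | 2-methoxy-4-[(2S)-5,6,7-trimethoxyspiro[chroman-4,3'-[1,2,4]trioxolan]-2-yl]phenol (both epimers at the spiro carbon, not isolated) | COc1cc([C@@H]2CC4(OCOO4)c3c(cc(OC)c(OC)c3OC)O2)ccc1O
A1 | alternative 1 | (2S,4S)-2-[4-(benzyloxy)-3-methoxyphenyl]-4-ethoxy-5,6,7-trimethoxychroman | COc1cc([C@@H]2C[C@H](OCC)c3c(cc(OC)c(OC)c3OC)O2)ccc1OCc1ccccc1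
A2 | alternative 1 | 4-(benzyloxy)-3-methoxybenzaldehyde bis(3,4,5-trimethoxyphenyl) acetal | COc1cc(C(Oc2cc(OC)c(OC)c(OC)c2)Oc2cc(OC)c(OC)c(OC)c2)ccc1OCc1ccccc1
A3 | alternative 1 | ethyl vinyl ether | C=COCC
A4 | alternative 2 | (S)-2-[4-(benzyloxy)-3-methoxyphenyl]-5,6,7-trimethoxy-2H-chromene | COc1cc([C@@H]2C=Cc3c(cc(OC)c(OC)c3OC)O2)ccc1OCc1ccccc1
A5 | alternative 2 | 1-[[(1S)-1-[4-(benzyloxy)-3-methoxyphenyl]prop-2-en-1-yl]oxy]-2-ethenyl-3,4,5-trimethoxybenzene | C=C[C@H](Oc1cc(OC)c(OC)c(OC)c1C=C)c1ccc(OCc2ccccc2)c(OC)c1
A6 | alternative 3 | (2S,4S)-2-[4-(benzyloxy)-3-methoxyphenyl]-4-[(tert-butyldimethylsilyl)oxy]-5,6,7-trimethoxychroman | COc1cc([C@@H]2C[C@H](O[Si](C)(C)C(C)(C)C)c3c(cc(OC)c(OC)c3OC)O2)ccc1OCc1ccccc1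
A7 | alternative 3 | (1S,3S)-1-[4-(benzyloxy)-3-methoxyphenyl]-3-(2-bromo-4,5,6-trimethoxyphenyl)-3-[(tert-butyldimethylsilyl)oxy]propan-1-ol | COc1cc([C@@H](O)C[C@H](O[Si](C)(C)C(C)(C)C)c2c(Br)cc(OC)c(OC)c2OC)ccc1OCc1ccccc1
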